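## Retrosynthetic overview

1. Numbering follows the chromane core (O1, C2, C3, C4, C4a, C5–C8, C8a; ring A is the benzo ring). Target 17 ⇐ acid removal of three MOM groups and one TBS group from 16 ⇐ oxidation of diarylalkyne 14 to the 1,2-diketone ⇐ Sonogashira coupling of 8-bromoflavan 12 with alkyne 13.
2. 12 ⇐ hydrogenation of C3=C4 in 11 ⇐ decarbonylation of the C3 formyl group of 2H-chromene-3-carbaldehyde 10; the formyl group is a temporary activating group.
3. Key disconnection: 10 ⇐ salicylaldehyde 5 + enal 7. Amine catalysis forms O1–C2 by asymmetric oxa-Michael addition, then closes the pyran ring at C3–C4 by intramolecular aldol condensation, which sets C2.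
4. Enabling feature: C4 is a benzylic carbon on C4a, ortho to the phenolic ring oxygen O1 on C8a of ring A, and C2 carries O1 and an aryl group. O1–C8a–C4a–C4 is therefore a latent salicylaldehyde and C2–C3 a latent β-aryl enal whose α-carbon C3 becomes nucleophilic as an enamine.
5. Ring order: ring A and both hydroxyphenyl rings are bought (5 comes from 2,4,6-trihydroxybenzaldehyde by bis-MOM protection and ortho-bromination, the bromine marking C8). The pyran ring is the only ring formed, in step 4.

Key step: step 4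

## Route

Step 1
Reactants: 1 2,4,6-trihydroxybenzaldehyde
Product: 3 2-hydroxy-4,6-bis(methoxymethoxy)benzaldehyde
Conditions: MOMCl (2.2 equiv), i-Pr2NEt, CH2Cl2, 0 °C to rt
Reagents that add atoms: 2 chloromethyl methyl ether (MOMCl), COCCl
Why: Williamson-type O-alkylation should take the 4-OH and one ortho-OH, because the last ortho-hydroxyl is held in a hydrogen bond to the formyl group and is the least nucleophilic.

Step 2
Reactants: 3 2-hydroxy-4,6-bis(methoxymethoxy)benzaldehyde
Product: 5 3-bromo-2-hydroxy-4,6-bis(methoxymethoxy)benzaldehyde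
Conditions: NBS (1.0 equiv), i-Pr2NH (10 mol %), CH2Cl2, −20 °C to 0 °C
Reagents that add atoms: 4 N-bromosuccinimide, O=C1CCC(=O)N1Br
Why: Electrophilic aromatic bromination should go ortho to the free phenol (position 3), since position 5 is flanked by two methoxymethoxy groups, and no acid is formed that could cleave the acetals.

Step 3
Reactants: 6 (E)-3-(4-hydroxyphenyl)prop-2-enal
Product: 7 (E)-3-[4-(methoxymethoxy)phenyl]prop-2-enal
Conditions: MOMCl (1.2 equiv), i-Pr2NEt, CH2Cl2, 0 °C
Reagents that add atoms: 2 chloromethyl methyl ether (MOMCl), COCCl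
Why: Williamson-type O-alkylation of the phenol with an amine base leaves the enal untouched and stops the phenol from acting as a competing oxa-Michael donor in step 4.

Step 4
Reactants: 5 3-bromo-2-hydroxy-4,6-bis(methoxymethoxy)benzaldehyde, 7 (E)-3-[4-(methoxymethoxy)phenyl]prop-2-enal
Product: 10 (R)-8-bromo-5,7-bis(methoxymethoxy)-2-[4-(methoxymethoxy)phenyl]-2H-chromene-3-carbaldehyde, via oxa-Michael adduct 8 (not isolated), via aldol adduct 9 (not isolated)
Conditions: (S)-2-[diphenyl(trimethylsilyloxy)methyl]pyrrolidine (20 mol %), 2-nitrobenzoic acid (20 mol %), 4 Å molecular sieves, toluene, rt, dark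
Reagents that add atoms: none
Why: The secondary amine condenses with enal 7 to an (E)-iminium ion, the free phenol of 5 adds reversibly to its β-carbon (O1–C2, oxa-Michael), and the enamine so formed attacks the ortho formyl carbon through its α-carbon (C3–C4, intramolecular aldol), after which dehydration and hydrolysis release 10 and the catalyst. The closest known reaction type is the prolinol silyl ether catalysed domino oxa-Michael/aldol condensation of salicylaldehydes with β-aryl enals, applied here to a more hindered phenol. The pyran ring is closed at C3–C4 in a 6-(enolexo)-exo-trig aldol mode. C2 is the only lasting stereocentre: the diphenyl(trimethylsilyloxy)methyl group of the (S)-catalyst shields the Re face of the iminium β-carbon, so oxygen adds to the Si face, giving the arrangement that is called (R) in 10 (C3 outranks the aryl group) and (S) once the formyl group is gone; because the oxa-Michael step is reversible, adducts of either configuration return to 5 and 7 until they close through the favoured catalyst-bound enamine, and the C3/C4 diastereomers of 9 converge on dehydration. The step needs O- before C-attack and 1,4- before 1,2-addition (iminium activation), one defined ring oxygen and one defined ring-closing carbonyl: the two MOM ethers leave only the hydroxyl between CHO and Br free, and that hydroxyl has a single ortho formyl group.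

Step 5
Reactants: 10 (R)-8-bromo-5,7-bis(methoxymethoxy)-2-[4-(methoxymethoxy)phenyl]-2H-chromene-3-carbaldehyde
Product: 11 (S)-8-bromo-5,7-bis(methoxymethoxy)-2-[4-(methoxymethoxy)phenyl]-2H-chromene
Conditions: RhCl(PPh3)3 (1.1 equiv), toluene, 100 °C, dark
Reagents that add atoms: none
Why: Tsuji–Wilkinson decarbonylation: the formyl C–H adds oxidatively to monovalent rhodium, CO migrates to the metal and the vinyl–H bond forms by reductive elimination, so the activating group leaves C3 while the C3=C4 bond, the C–Br bond, the acetals and C2 stay unchanged.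

Step 6
Reactants: 11 (S)-8-bromo-5,7-bis(methoxymethoxy)-2-[4-(methoxymethoxy)phenyl]-2H-chromene
Product: 12 (S)-8-bromo-5,7-bis(methoxymethoxy)-2-[4-(methoxymethoxy)phenyl]chromane
Conditions: H2 (1 atm), RhCl(PPh3)3 (5 mol %), benzene/EtOH (1:1), rt
Reagents that add atoms: none
Why: Homogeneous hydrogenation with RhCl(PPh3)3 should add H2 to the cis-disubstituted, styrene-type C3=C4 bond without cleaving the benzylic C2–O1 bond or the C–Br bond, and C2 is not involved.

Step 7
Reactants: 12 (S)-8-bromo-5,7-bis(methoxymethoxy)-2-[4-(methoxymethoxy)phenyl]chromane, 13 tert-butyl(4-ethynylphenoxy)dimethylsilane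
Product: 14 (S)-tert-butyl{4-[(5,7-bis(methoxymethoxy)-2-[4-(methoxymethoxy)phenyl]chroman-8-yl)ethynyl]phenoxy}dimethylsilane
Conditions: PdCl2(PhCN)2 (3 mol %), P(t-Bu)3 (6 mol %), CuI (2 mol %), i-Pr2NH, 1,4-dioxane, rt to 50 °C
Reagents that add atoms: none
Why: Sonogashira coupling, in which the bulky electron-rich phosphine lets zerovalent palladium insert into the hindered, electron-rich C8–Br bond, and no benzofuran can form because both oxygens ortho to C8 are ethers.

Step 8
Reactants: 14 (S)-tert-butyl{4-[(5,7-bis(methoxymethoxy)-2-[4-(methoxymethoxy)phenyl]chroman-8-yl)ethynyl]phenoxy}dimethylsilane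
Product: 16 (S)-1-{5,7-bis(methoxymethoxy)-2-[4-(methoxymethoxy)phenyl]chroman-8-yl}-2-{4-[(tert-butyldimethylsilyl)oxy]phenyl}ethane-1,2-dione
Conditions: KMnO4, NaHCO3, MgSO4, acetone/H2O, 0 °C to rt
Reagents that add atoms: 15 potassium permanganate, [K+].[O-][Mn](=O)(=O)=O
Why: Buffered permanganate oxidation of a diarylalkyne to a benzil should be selective because the alkyne is the only non-aromatic π-bond, and the neutral medium spares the acetals and the silyl ether.

Step 9
Reactants: 16 (S)-1-{5,7-bis(methoxymethoxy)-2-[4-(methoxymethoxy)phenyl]chroman-8-yl}-2-{4-[(tert-butyldimethylsilyl)oxy]phenyl}ethane-1,2-dione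
Product: 17 (S)-1-[5,7-dihydroxy-2-(4-hydroxyphenyl)chroman-8-yl]-2-(4-hydroxyphenyl)ethane-1,2-dione (CNP0332855.1)
Conditions: HCl (1.25 M in MeOH), THF, 40 °C; aqueous work-up
Reagents that add atoms: none
Why: Acid-catalysed methanolysis (acetal exchange and silyl ether solvolysis) should cleave the three MOM ethers and the aryl TBS ether in one operation under conditions too mild to ionise the C2–O1 bond, so the (S)-configuration is kept.

## Compound list

1 | 2,4,6-trihydroxybenzaldehyde | O=Cc1c(O)cc(O)cc1O | starting material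
2 | chloromethyl methyl ether (MOMCl) | COCCl | starting material
3 | 2-hydroxy-4,6-bis(methoxymethoxy)benzaldehyde | O=Cc1c(O)cc(OCOC)cc1OCOC | intermediate
4 | N-bromosuccinimide | O=C1CCC(=O)N1Br | starting material
5 | 3-bromo-2-hydroxy-4,6-bis(methoxymethoxy)benzaldehyde | O=Cc1c(O)c(Br)c(OCOC)cc1OCOC | intermediate
6 | (E)-3-(4-hydroxyphenyl)prop-2-enal | O=C/C=C/c1ccc(O)cc1 | starting material
7 | (E)-3-[4-(methoxymethoxy)phenyl]prop-2-enal | O=C/C=C/c1ccc(OCOC)cc1 | intermediate
8 | (S)-3-[2-bromo-6-formyl-3,5-bis(methoxymethoxy)phenoxy]-3-[4-(methoxymethoxy)phenyl]propanal (oxa-Michael adduct, drawn as the free aldehyde of the catalyst-bound enamine) | COCOc1cc(OCOC)c(C=O)c(c1Br)O[C@H](c1ccc(OCOC)cc1)CC=O | intermediate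
9 | (2S)-8-bromo-4-hydroxy-5,7-bis(methoxymethoxy)-2-[4-(methoxymethoxy)phenyl]chromane-3-carbaldehyde (aldol adduct, C3/C4 diastereomers, drawn as the free aldehyde) | COCOc1cc(OCOC)c2c(c1Br)O[C@H](c1ccc(OCOC)cc1)C(C=O)C2O | intermediate
10 | (R)-8-bromo-5,7-bis(methoxymethoxy)-2-[4-(methoxymethoxy)phenyl]-2H-chromene-3-carbaldehyde | COCOc1cc(OCOC)c2c(c1Br)O[C@H](c1ccc(OCOC)cc1)C(C=O)=C2 | intermediate
11 | (S)-8-bromo-5,7-bis(methoxymethoxy)-2-[4-(methoxymethoxy)phenyl]-2H-chromene | COCOc1cc(OCOC)c2c(c1Br)O[C@H](c1ccc(OCOC)cc1)C=C2 | intermediate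
12 | (S)-8-bromo-5,7-bis(methoxymethoxy)-2-[4-(methoxymethoxy)phenyl]chromane | COCOc1cc(OCOC)c2c(c1Br)O[C@H](c1ccc(OCOC)cc1)CC2 | intermediate
13 | tert-butyl(4-ethynylphenoxy)dimethylsilane | C#Cc1ccc(O[Si](C)(C)C(C)(C)C)cc1 | starting material
14 | (S)-tert-butyl{4-[(5,7-bis(methoxymethoxy)-2-[4-(methoxymethoxy)phenyl]chroman-8-yl)ethynyl]phenoxy}dimethylsilane | CC(C)(C)[Si](C)(C)Oc1ccc(cc1)C#Cc1c(OCOC)cc(OCOC)c2c1O[C@H](c1ccc(OCOC)cc1)CC2 | intermediate
15 | potassium permanganate | [K+].[O-][Mn](=O)(=O)=O | starting material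
16 | (S)-1-{5,7-bis(methoxymethoxy)-2-[4-(methoxymethoxy)phenyl]chroman-8-yl}-2-{4-[(tert-butyldimethylsilyl)oxy]phenyl}ethane-1,2-dione | O=C(C(=O)c1c(OCOC)cc(OCOC)c2c1O[C@H](c1ccc(OCOC)cc1)CC2)c1ccc(O[Si](C)(C)C(C)(C)C)cc1 | intermediate
17 | (S)-1-[5,7-dihydroxy-2-(4-hydroxyphenyl)chroman-8-yl]-2-(4-hydroxyphenyl)ethane-1,2-dione | O=C(C(=O)c1c(O)cc(O)c2c1O[C@H](c1ccc(O)cc1)CC2)c1ccc(O)cc1 | target

## Step count and risks

Total step count: 9.
Longest linear sequence: 8 steps (1 → 3 → 5 → 10 → 11 → 12 → 14 → 16 → 17); step 3 is a one-step side branch.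

Steps most likely to fail:

1. Step 4 (key step). The hindered, hydrogen-bonded phenol may add too slowly to the electron-rich enal, and the electron-rich formyl group may close too slowly, so that conversion stalls or facial selectivity at C2 is poor. Fallback, setting out from 5 and 7 and coming back at 11 (steps 4 and 5 are by-passed): enal 7 is reduced (NaBH4, CeCl3·7H2O, MeOH, 0 °C) to (E)-3-[4-(methoxymethoxy)phenyl]prop-2-en-1-ol F1 and acylated (ClCO2Me, pyridine, CH2Cl2) to (E)-3-[4-(methoxymethoxy)phenyl]allyl methyl carbonate F2. Aldehyde 5 is methylenated by a Wittig reaction (Ph3P=CH2 in excess, THF) to 2-bromo-3,5-bis(methoxymethoxy)-6-vinylphenol F3. Iridium-catalysed asymmetric allylic etherification of F2 with the lithium phenoxide of F3 ([Ir(cod)Cl]2 and the enantiomer of the binaphthol-derived N,N-bis(1-phenylethyl)phosphoramidite ligand that leads to the S ether, THF, rt) should give the branched ether (S)-2-bromo-1,5-bis(methoxymethoxy)-3-({1-[4-(methoxymethoxy)phenyl]prop-2-en-1-yl}oxy)-4-vinylbenzene F4. Ring-closing metathesis (second-generation Grubbs catalyst RuCl2(H2IMes)(PCy3)(=CHPh), CH2Cl2, 40 °C) then closes the same C3–C4 bond and gives 11.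

2. Step 5. At the temperature needed for CO extrusion the 2H-chromene may open electrocyclically to an ortho-quinone methide and re-close, which would erode the configuration at C2; CO loss may also stay incomplete. Fallback, setting out from 10 and coming back at 12 (11 is by-passed): the C3=C4 bond of 10 is hydrogenated first ([Ir(cod)(PCy3)(py)]PF6, H2, CH2Cl2, rt) to (2S)-8-bromo-5,7-bis(methoxymethoxy)-2-[4-(methoxymethoxy)phenyl]chromane-3-carbaldehyde F5 (mixture at C3, which is immaterial). This saturated aldehyde cannot ring-open pericyclically and should lose CO with RhCl(PPh3)3 at lower temperature (toluene, 70–80 °C, neutral conditions to avoid β-elimination of the ring oxygen), giving 12 directly.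

3. Step 7. Oxidative addition at the doubly ortho-oxygenated, electron-rich C8–Br bond may be so slow that copper-mediated alkyne homocoupling and protodebromination take over. Fallback, setting out from 12 and coming back at 16 (14 and steps 7 and 8 are by-passed): bromine–lithium exchange (n-BuLi, THF, −78 °C) gives (S)-{5,7-bis(methoxymethoxy)-2-[4-(methoxymethoxy)phenyl]chroman-8-yl}lithium F6. Acylation with N,N'-dimethoxy-N,N'-dimethyloxamide (Weinreb ketone synthesis) gives (S)-2-{5,7-bis(methoxymethoxy)-2-[4-(methoxymethoxy)phenyl]chroman-8-yl}-N-methoxy-N-methyl-2-oxoacetamide F7. Addition of {4-[(tert-butyldimethylsilyl)oxy]phenyl}magnesium bromide F8 (from (4-bromophenoxy)(tert-butyl)dimethylsilane and Mg, THF) to the chelating amide carbonyl of F7, whose keto group is shielded by the two ortho substituents of ring A, should give diketone 16.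

Further compounds
F1 | step 4 | (E)-3-[4-(methoxymethoxy)phenyl]prop-2-en-1-ol | OC/C=C/c1ccc(OCOC)cc1
F2 | step 4 | (E)-3-[4-(methoxymethoxy)phenyl]allyl methyl carbonate | COC(=O)OC/C=C/c1ccc(OCOC)cc1
F3 | step 4 | 2-bromo-3,5-bis(methoxymethoxy)-6-vinylphenol | C=Cc1c(O)c(Br)c(OCOC)cc1OCOC
F4 | step 4 | (S)-2-bromo-1,5-bis(methoxymethoxy)-3-({1-[4-(methoxymethoxy)phenyl]prop-2-en-1-yl}oxy)-4-vinylbenzene | C=Cc1c(OCOC)cc(OCOC)c(Br)c1O[C@H](c1ccc(OCOC)cc1)C=C
F5 | step 5 | (2S)-8-bromo-5,7-bis(methoxymethoxy)-2-[4-(methoxymethoxy)phenyl]chromane-3-carbaldehyde | COCOc1cc(OCOC)c2c(c1Br)O[C@H](c1ccc(OCOC)cc1)C(C=O)C2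
F6 | step 7 | (S)-{5,7-bis(methoxymethoxy)-2-[4-(methoxymethoxy)phenyl]chroman-8-yl}lithium | [Li]c1c(OCOC)cc(OCOC)c2c1O[C@H](c1ccc(OCOC)cc1)CC2
F7 | step 7 | (S)-2-{5,7-bis(methoxymethoxy)-2-[4-(methoxymethoxy)phenyl]chroman-8-yl}-N-methoxy-N-methyl-2-oxoacetamide | CON(C)C(=O)C(=O)c1c(OCOC)cc(OCOC)c2c1O[C@H](c1ccc(OCOC)cc1)CC2
F8 | step 7 | {4-[(tert-butyldimethylsilyl)oxy]phenyl}magnesium bromide | Br[Mg]c1ccc(O[Si](C)(C)C(C)(C)C)cc1
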